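## Structural features

Compound 33 is an elemane-type lactone: a single cyclohexane (C5 to C10) carrying a trans-fused α-methylene-γ-butyrolactone across C6–C7 (ring O6, C6, C7, C11, C12; exocyclic C11=C13). C10 is quaternary with methyl C14 and vinyl C1=C2; its neighbour C5 bears the 3-hydroxyprop-1-en-2-yl unit C4(=C3)–C15; C8 carries the ester of (R)-3-hydroxy-2-methylpropanoic acid; C9 is the only ring methylene. The five ring stereocentres are contiguous (C10, C5, C6, C7, C8). Taking β as the face of C11 at C7, the C5 side chain and C1 are β and O6, O8 and C14 are α, so C5 to C8 are all-trans and equatorial while the vinyl group is axial and cis to the C5 side chain. Fragile points are the exo-methylene lactone (Michael acceptor), the base-labile α-centre of the acyl side chain, migration of the lactone from O6 to a free O8, and, in intermediates, a C5–H lying between a C4 carbonyl and the C6 acyloxy group. The real difficulty is the quaternary C10 and its relation to the C5–C8 array. C10 holds a one-carbon branch (C1) beside the ring methylene C9. This is the pattern left when the C1–C10 epoxide of a seven-membered ring (C1, C10, C5, C6, C7, C8, C9) opens at C10 and C9 shifts from C1 to C10, and the key step uses exactly that.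

## Logic of the disconnections

**Acyl side chain.** The two O–Si bonds of 32 and then the O8–acyl bond are cut, giving 27 and 30 (joined through 31). The acyl group holds an epimerisable centre, so it should enter only after all enolate chemistry. The gain is one stereocentre and four carbons removed to 30, which comes from 28 through 29. The forward demand is that O8 be freed in 26 without touching O15, and that the ester form without epimerisation.

**C11=C13.** The exocyclic alkene of 26 is cut back to the lactone CH2 of 23 (through 24 and 25). The Michael acceptor is thereby kept out of most of the route. The demand is enolisation at C11 only.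

**C1=C2 and C4=C3.** Both alkenes of 23 are traced to carbonyl groups in 22. This exposes the keto aldehyde that a ring contraction delivers. The demand is methylenation without base, because C5–H of 22 lies between the C4 carbonyl and the C6 acyloxy group.

**C9–C10 (key).** In 22 the C9–C10 bond is cut, C9 is rejoined to C1 and an oxygen bridges C1 and C10, which gives 21. A formyl-bearing quaternary carbon next to a ring CH2 is the retron of an epoxide-to-aldehyde 1,2-shift. The gain is that the quaternary stereocentre becomes an epoxide carbon on a seven-membered ring, whose face can be set from the C5 side chain. The demand is opening at C10, migration of C9 and not of hydride, and a β-epoxide, since C10 forms with inversion.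

**Epoxide and C4 carbonyl.** The epoxide C–O bonds and the C4 carbonyl of 21 are taken back through 20 to the alkene and C4 hydroxyl of 19, and to its silyl ether 18. The C4 hydroxyl is homoallylic to C1=C10 and sits on the β face through C5, so it can deliver oxygen to the required face before becoming the carbonyl. The C4 configuration is therefore of no consequence. The demand is a directed rather than a sterically controlled epoxidation, with O8 masked so that it cannot direct to the α face.

**C1=C10.** The ring alkene of 18 is cut by metathesis logic to the diene 17. The gain is a monocyclic lactone. The demand is closure of a trisubstituted alkene in a trans-fused five-seven system.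

**C8–C9.** The allyl group of 17 is removed through 16 to the formyl group of 15. C8 is a carbinol beside C7, the retron of an allyl-metal addition. The demand is reagent-controlled delivery to the Si face under neutral conditions, since 15 is a β-acyloxy aldehyde and a free O8 could take over the lactone.

**C6–C7 and O6–C12.** The aldol bond and the lactone bond are cut and the C8 oxidation level is adjusted through 14, which leads from 15 through 13 and 12 to 11 and 8. A carbinol at C6 next to a C7 carrying an acyl carbon and a CH2CO2 arm is the retron of a succinate syn-aldol, and the adduct closes to the trans lactone by itself. The gain is two fragments of similar size, 11 (from 9 and 10) and 8. The demand is auxiliary control over an α-branched aldehyde that can isomerise, and cleavage of the imide beside the lactone.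

**C4–C5.** The aldol bond of 8 is cut (through 7, 6 and 5) to 3 and 4, and 3 to 1 and 2. C5 bears an isopropenyl group next to an acyl carbon and C4 is a carbinol, the retron of a deconjugative syn-aldol. The same step brings in O4 (later the directing group and the ketone) and C15 already silylated. The demand is reaction of the dienolate at its α-carbon and auxiliary control of C5.

## Other disconnections considered

**Alternative 1:** The cut is at C10–C1 and C5–C4, with C1=C2 and C4=C3 traced to one cyclobutene double bond. Forward, enone A1, (S)-5-(tert-butyldimethylsilyloxy)-3-methylcyclohex-2-en-1-one, would be irradiated at 350 nm with alkyne A2, tert-butyldiphenyl(prop-2-yn-1-yloxy)silane, to give the cis-fused cyclobutene A3. Ring-opening metathesis of A3 with ethene would then turn C1=C4 into the vinyl group and the 1,1-disubstituted alkene.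

- In its favour: C10, C5 and both alkenes at their final oxidation level come from two steps, the cis fusion enforces the cis relation of C1 and C4, and ring strain drives the ethenolysis.
- Against it here: nothing in A1 or A2 controls the orientation of the alkyne (C4 must bond to C5). The face is chosen only by the remote C8 silyl ether. A3 is a β,γ-unsaturated ketone that may react on under the lamp by 1,3-acyl shift. C6 and C7 remain a ketone and a methylene, so the lactone still needs a regioselective C7 alkylation beside a β-silyloxy group and a face-selective reduction. A1 must also be secured as one enantiomer.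
- Comparison: on structure the two plans are equal, since each creates C10 in one step with C1 and C4 cis. On mechanism the chosen plan is stronger: the alternative rests on a stepwise biradical cycloaddition with two open selectivity questions, whereas the chosen plan has one (carbon against hydride shift) and takes the C10 configuration stereospecifically from an epoxide placed by a tethered reagent. On step economy the alternative is the better, probably by eight to ten steps, and it needs no carbonyl methylenation.

**Alternative 2:** The cut is at O6–C12 and C12–C11, so that the lactone carbonyl comes from carbon monoxide. Forward, ethynyl alcohol A4 (C6–OH trans to a C7 ethynyl group that supplies C11 and C13, both primary hydroxyls as tert-butyldiphenylsilyl ethers) would be treated with PdCl2 and thiourea under CO. Alkoxycarbonylation of divalent palladium at O6 and syn addition across the alkyne would close the five-membered ring and give A5, the bis(silyl) ether of 33.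

- In its favour: ring and exocyclic alkene form in one neutral step at the very end, no enolate is needed, and the C8 ester can already be in place, so the selective unmasking of O8 (step 19) disappears.
- Against it here: it is an endgame tactic and leaves C10 and the C5–C8 array unsolved. A4 needs an ethynyl group trans to O6 on a fully substituted ring. The C11≡C13 alkyne and the C4=C3 alkene form a 1,6-enyne that divalent palladium may cycloisomerise.
- Comparison: on structure it equals steps 7 and 18 of the chosen plan in bonds formed and is better in protecting-group economy. On mechanism it is better for the base-sensitive ester, while the chosen plan is better in that no late transition metal meets the triene. On step economy it is equal or slightly better for the endgame, but the chosen plan needs the lactone early as the rigid template for ring closure and face control, so the tactic cannot simply be grafted on.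

**Alternative 3:** The cut is at C7–C8. Forward, aldehyde A6, an open chain from the C8 formyl group through C9, C10, C5 and C6 to a (Z)-2-(pinacolborylmethyl)enoate at C7=C11, would close on warming or with Sc(OTf)3 to cyclohexanol A7. The closure passes through a chair of B, O, C8, C7, C11 and C13 and moves the alkene to C11=C13.

- In its favour: the closed transition state turns the (Z) geometry into the trans relation of O8 and C11. The ring, C7 and C8 arise together. The acrylate is in place for lactonisation onto O6 without enolate chemistry, and O8–H is free for acylation.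
- Against it here: A6 must already hold the quaternary C10 beside C5 and C6 in an open chain, which moves the hardest centre to acyclic chemistry with no built-in answer. Ester-bearing allylboronates are weak nucleophiles, and the sense of closure relative to C6 depends on which chair the tether adopts.
- Comparison: on structure the alternative is better in stereocentres per step (one ring, one C–C bond, two stereocentres and C11=C13, against one ring, one bond and one stereocentre). On mechanism the two are equal, both being stereospecific, but the chosen plan creates C10 whereas the alternative presupposes it. On step economy the alternative's endgame is shorter by two or three steps, though the total is unlikely to be lower once A6 is made.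

Key step: step 16

Assumption: aldehyde 4, both oxazolidinones, the acid chlorides 2 and 10 and the allylborane of step 10 are taken as purchased; the locants C1 to C15 and the α/β labels defined above apply to every intermediate, open-chain ones included.

Abbreviations: TBS = tert-butyldimethylsilyl, TES = triethylsilyl, TBDPS = tert-butyldiphenylsilyl.

## Steps

Step 1
Reactants: 1 (R)-4-benzyl-1,3-oxazolidin-2-one; 2 3-methylbut-2-enoyl chloride
Product: 3 (R)-4-benzyl-3-(3-methylbut-2-enoyl)-1,3-oxazolidin-2-one
Conditions: n-BuLi, THF, −78 °C; then 2, −78 → 0 °C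
Reagents that add atoms: none
Why: N-acylation of the lithiated oxazolidinone by an acid chloride, the standard loading of the auxiliary; no stereocentre is formed.

Step 2
Reactants: 3 (R)-4-benzyl-3-(3-methylbut-2-enoyl)-1,3-oxazolidin-2-one; 4 2-(TBDPS-oxy)acetaldehyde
Product: 5 (R)-4-benzyl-3-[(2R,3R)-4-(TBDPS-oxy)-3-hydroxy-2-(prop-1-en-2-yl)butanoyl]-1,3-oxazolidin-2-one
Conditions: n-Bu2BOTf, Et3N, CH2Cl2, −78 → 0 °C; 4, −78 → 0 °C; pH 7 buffer, MeOH, H2O2
Reagents that add atoms: none
Why: Deconjugative Evans syn-aldol: γ-deprotonation gives the boron dienolate, which should react at its α-carbon through a Zimmerman–Traxler chair. The (R)-benzyl auxiliary sets C5 (chain C2), and the C4 carbinol arises syn but its configuration is immaterial; the step brings in C10, C14, O4 and the silylated C15 at once.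

Step 3
Reactants: 5 (R)-4-benzyl-3-[(2R,3R)-4-(TBDPS-oxy)-3-hydroxy-2-(prop-1-en-2-yl)butanoyl]-1,3-oxazolidin-2-one
Product: 6 (2R,3R)-4-(TBDPS-oxy)-3-hydroxy-N-methoxy-N-methyl-2-(prop-1-en-2-yl)butanamide
Conditions: MeNH(OMe)·HCl, AlMe3, CH2Cl2, −20 → 0 °C
Reagents that add atoms: N,O-dimethylhydroxylamine hydrochloride, CNOC.Cl
Why: Aluminium-amide transamination of a β-hydroxy imide to the Weinreb amide, assisted by the free hydroxyl; the auxiliary is released and no stereocentre is touched.

Step 4
Reactants: 6 (2R,3R)-4-(TBDPS-oxy)-3-hydroxy-N-methoxy-N-methyl-2-(prop-1-en-2-yl)butanamide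
Product: 7 (2R,3R)-4-(TBDPS-oxy)-N-methoxy-N-methyl-2-(prop-1-en-2-yl)-3-(TES-oxy)butanamide
Conditions: Et3SiCl, imidazole, DMF, 0 °C → rt
Reagents that add atoms: chlorotriethylsilane, CC[Si](Cl)(CC)CC
Why: Silylation of the secondary alcohol; the triethylsilyl ether is chosen because it can later be removed beside the TBS and TBDPS ethers.

Step 5
Reactants: 7 (2R,3R)-4-(TBDPS-oxy)-N-methoxy-N-methyl-2-(prop-1-en-2-yl)-3-(TES-oxy)butanamide
Product: 8 (2R,3R)-4-(TBDPS-oxy)-2-(prop-1-en-2-yl)-3-(TES-oxy)butanal
Conditions: i-Bu2AlH, THF, −78 °C; aq. Rochelle salt; used crude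
Reagents that add atoms: none
Why: Weinreb amide reduction stops at the aldehyde through the chelated tetrahedral intermediate; low temperature and immediate use should keep the α-centre and the β,γ-alkene in place.

Step 6
Reactants: 9 (S)-4-benzyl-1,3-oxazolidin-2-one; 10 methyl 4-chloro-4-oxobutanoate
Product: 11 methyl 4-[(S)-4-benzyl-2-oxo-1,3-oxazolidin-3-yl]-4-oxobutanoate
Conditions: n-BuLi, THF, −78 °C; then 10, −78 → 0 °C
Reagents that add atoms: none
Why: N-acylation of the lithiated oxazolidinone by the acid chloride; the acid chloride reacts far faster than the methyl ester.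

Step 7
Reactants: 11 methyl 4-[(S)-4-benzyl-2-oxo-1,3-oxazolidin-3-yl]-4-oxobutanoate; 8 (2R,3R)-4-(TBDPS-oxy)-2-(prop-1-en-2-yl)-3-(TES-oxy)butanal
Product: 13 (S)-4-benzyl-3-[(2R,3S)-2-{(3S,4R)-5-(TBDPS-oxy)-2-methyl-4-(TES-oxy)pent-1-en-3-yl}-5-oxooxolane-3-carbonyl]-1,3-oxazolidin-2-one, via hydroxy ester aldol adduct 12 (not isolated)
Conditions: n-Bu2BOTf, i-Pr2NEt, CH2Cl2, −78 → 0 °C; 8, −78 → 0 °C; pH 7 buffer, MeOH, H2O2; then PPTS (cat.), 4 Å MS, PhMe, 40 °C
Reagents that add atoms: none
Why: Evans syn-aldol: boron enolisation occurs at the imide α-CH2, and the (S)-auxiliary sets C7 and C6 through a Zimmerman–Traxler chair, reagent control being expected to override the C5 centre of the aldehyde. The γ-hydroxy ester then closes under mild acid (5-exo-trig acyl substitution) to the trans lactone, which fixes O6–C12 before any O8 exists.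

Step 8
Reactants: 13 (S)-4-benzyl-3-[(2R,3S)-2-{(3S,4R)-5-(TBDPS-oxy)-2-methyl-4-(TES-oxy)pent-1-en-3-yl}-5-oxooxolane-3-carbonyl]-1,3-oxazolidin-2-one
Product: 14 S-ethyl (2R,3S)-2-{(3S,4R)-5-(TBDPS-oxy)-2-methyl-4-(TES-oxy)pent-1-en-3-yl}-5-oxooxolane-3-carbothioate
Conditions: EtSH, n-BuLi, THF, 0 °C
Reagents that add atoms: ethanethiol, CCS
Why: Thiolate cleavage of the exocyclic imide carbonyl to the thioester; the soft, weakly basic nucleophile should leave the lactone and the C7 centre alone.

Step 9
Reactants: 14 S-ethyl (2R,3S)-2-{(3S,4R)-5-(TBDPS-oxy)-2-methyl-4-(TES-oxy)pent-1-en-3-yl}-5-oxooxolane-3-carbothioate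
Product: 15 (2R,3S)-2-{(3S,4R)-5-(TBDPS-oxy)-2-methyl-4-(TES-oxy)pent-1-en-3-yl}-5-oxooxolane-3-carbaldehyde
Conditions: Et3SiH, Pd/CaCO3 poisoned with Pb(OAc)2 (cat.), acetone, rt; used crude
Reagents that add atoms: none
Why: Fukuyama reduction of a thioester to the aldehyde under neutral conditions, so the β-acyloxy aldehyde is not exposed to base; the poisoned catalyst should spare the 1,1-disubstituted alkene.

Step 10
Reactants: 15 (2R,3S)-2-{(3S,4R)-5-(TBDPS-oxy)-2-methyl-4-(TES-oxy)pent-1-en-3-yl}-5-oxooxolane-3-carbaldehyde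
Product: 16 (4R,5S)-4-[(1S)-1-hydroxybut-3-en-1-yl]-5-{(3S,4R)-5-(TBDPS-oxy)-2-methyl-4-(TES-oxy)pent-1-en-3-yl}oxolan-2-one
Conditions: (−)-Ipc2B(allyl) [from (+)-α-pinene], Et2O, −78 °C; then NaBO3·4H2O, THF/H2O, rt
Reagents that add atoms: (−)-B-allyldiisopinocampheylborane, C=CCB([C@@H]1C[C@@H]2C[C@H]([C@H]1C)C2(C)C)[C@@H]1C[C@@H]2C[C@H]([C@H]1C)C2(C)C
Why: Brown allylboration through a closed chair; the isopinocampheyl ligands direct allyl to the Si face of the aldehyde and so set C8 as S (O8 on the α face) under reagent control. The mild perborate work-up is chosen to avoid lactone migration to the new hydroxyl.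

Step 11
Reactants: 16 (4R,5S)-4-[(1S)-1-hydroxybut-3-en-1-yl]-5-{(3S,4R)-5-(TBDPS-oxy)-2-methyl-4-(TES-oxy)pent-1-en-3-yl}oxolan-2-one
Product: 17 (4S,5S)-4-[(1S)-1-(TBS-oxy)but-3-en-1-yl]-5-{(3S,4R)-5-(TBDPS-oxy)-2-methyl-4-(TES-oxy)pent-1-en-3-yl}oxolan-2-one
Conditions: t-BuMe2SiOTf, 2,6-lutidine, CH2Cl2, −78 → 0 °C
Reagents that add atoms: tert-butyldimethylsilyl trifluoromethanesulfonate, CC(C)(C)[Si](C)(C)OS(=O)(=O)C(F)(F)F
Why: Silylation of the hindered secondary alcohol under non-nucleophilic conditions; it blocks O8 as a directing group and as a lactone acceptor.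

Step 12
Reactants: 17 (4S,5S)-4-[(1S)-1-(TBS-oxy)but-3-en-1-yl]-5-{(3S,4R)-5-(TBDPS-oxy)-2-methyl-4-(TES-oxy)pent-1-en-3-yl}oxolan-2-one
Product: 18 cycloheptene lactone (C1=C10 with 10-methyl; 5β-[(1R)-2-(TBDPS-oxy)-1-(TES-oxy)ethyl]; O6(α)–C12 lactone with C11 on 7β; 8α-TBS-oxy)
Conditions: second-generation Grubbs catalyst RuCl2(=CHPh)(PCy3)(H2IMes) (10 mol%), PhMe (2 mM), 80 °C
Reagents that add atoms: none
Why: Ring-closing metathesis: the ruthenium alkylidene should load at the allyl terminus and close onto the isopropenyl group, giving the trisubstituted C1=C10 alkene with loss of ethene; no stereocentre is formed.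

Step 13
Reactants: 18 cycloheptene lactone (4-TES ether)
Product: 19 cycloheptene lactone with free (4R)-hydroxyl (otherwise as 18)
Conditions: PPTS, MeOH/CH2Cl2, 0 °C
Reagents that add atoms: none
Why: Acid-catalysed methanolysis removes the triethylsilyl ether much faster than the secondary TBS or the primary TBDPS ether.

Step 14
Reactants: 19 cycloheptene lactone with free (4R)-hydroxyl
Product: 20 1β,10β-epoxy alcohol (otherwise as 19)
Conditions: VO(acac)2 (cat.), t-BuOOH, CH2Cl2, 0 °C → rt
Reagents that add atoms: tert-butyl hydroperoxide, CC(C)(C)OO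
Why: Hydroxyl-directed epoxidation of a homoallylic alcohol: the vanadate ester at O4, tethered through C5, can reach only the β face of C1=C10. The epoxide should therefore form syn to the C5 side chain and anti to O6 and O8, whatever the C4 configuration.

Step 15
Reactants: 20 1β,10β-epoxy alcohol
Product: 21 1β,10β-epoxy ketone, 5β-[2-(TBDPS-oxy)acetyl] (the rearrangement precursor)
Conditions: Dess–Martin periodinane, NaHCO3, CH2Cl2, 0 °C → rt; used without delay
Reagents that add atoms: none
Why: Buffered Dess–Martin oxidation turns the C4 carbinol into the ketone without base, so neither the epoxide nor the lactone oxygen is lost by β-elimination from C5; the C4 stereocentre disappears.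

Step 16
Reactants: 21 1β,10β-epoxy ketone
Product: 22 cyclohexane keto aldehyde (10β-formyl, 10α-methyl; 5β-[2-(TBDPS-oxy)acetyl]; 6α,12-lactone with C11 on 7β; 8α-TBS-oxy)
Conditions: MeAl(OAr)2 (Ar = 4-bromo-2,6-di-tert-butylphenyl; from AlMe3 and 2 ArOH; 3 equiv), CH2Cl2, −78 → −20 °C
Reagents that add atoms: none
Why: The aluminium centre binds the epoxide oxygen and the C10–O bond ionises at the tertiary carbon, the only site that can carry the charge. As that bond lengthens, the C1–C9 σ bond shifts from C1 to C10 on the face opposite the departing oxygen, and the aluminium alkoxide left at C1 collapses to the aldehyde. The closest known reaction type is the rearrangement of trisubstituted epoxides, 1-methylcycloalkene oxides included, to α-quaternary aldehydes by this bulky aluminium bis(aryloxide). The cyclohexane is closed by ring contraction through a suprafacial 1,2-alkyl shift, not by an exo or endo cyclisation. C10 is the one new stereocentre; it forms with inversion, so its configuration (C1 β, C14 α) is dictated by the β-epoxide of step 14. The step needs cleavage at C10 only, migration of carbon in preference to hydride from C1, and no loss of the C5 proton or capture of C10 by a neighbouring oxygen. The tertiary centre secures the first; the bulky ligand set, which turns the C1–O–Al unit away from C14 and lines up C9, favours the second; and the C4 carbonyl (no cation can develop at C5), the low temperature, the base-free medium and the hindered silyl ether at O8 guard against the rest.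

Step 17
Reactants: 22 cyclohexane keto aldehyde
Product: 23 diene lactone (10β-vinyl C1=C2, C4=C3 methylidene, otherwise as 22)
Conditions: Zn, CH2Br2, TiCl4, THF (reagent aged at 0–5 °C); 22, CH2Cl2, 0 °C → rt
Reagents that add atoms: dibromomethane, BrCBr
Why: Takai–Lombardo methylenation: the zinc–titanium methylene reagent converts the hindered aldehyde and the ketone without enolisation. C5, which lies between the ketone and the β-acyloxy C6, should therefore neither epimerise nor eliminate, and the lactone is inert.

Step 18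
Reactants: 23 diene lactone
Product: 26 triene lactone with C11=C13 methylidene (8α-TBS-oxy and 15-TBDPS-oxy retained), via Mannich base 24 (not isolated), via ammonium iodide 25 (not isolated)
Conditions: LiN(SiMe3)2, THF, −78 °C; Me2N=CH2+ I−, −78 → 0 °C; MeI, CH2Cl2, rt; aq. NaHCO3, rt
Reagents that add atoms: N,N-dimethylmethylideneammonium iodide (Eschenmoser's salt), C=[N+](C)C.[I-]
Why: Lactone α-methylenation by Mannich reaction of the kinetic lactone enolate, quaternisation and β-elimination; C11 is the only enolisable position, and its temporary stereocentre is lost on elimination.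

Step 19
Reactants: 26 triene lactone with C11=C13 methylidene
Product: 27 8α-hydroxy triene lactone (15-TBDPS ether retained)
Conditions: 48% aq. HF, MeCN, 0 °C → rt
Reagents that add atoms: none
Why: Acidic desilylation cleaves the secondary TBS ether far faster than the primary TBDPS ether; the absence of base should protect the exo-methylene lactone and keep the lactone on O6.

Step 20
Reactants: 28 methyl (R)-3-hydroxy-2-methylpropanoate
Product: 29 methyl (R)-3-(TBS-oxy)-2-methylpropanoate
Conditions: t-BuMe2SiCl, imidazole, CH2Cl2, rt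
Reagents that add atoms: tert-butyldimethylsilyl chloride, CC(C)(C)[Si](C)(C)Cl
Why: Silylation of the primary alcohol; the stereocentre is not involved.

Step 21
Reactants: 29 methyl (R)-3-(TBS-oxy)-2-methylpropanoate
Product: 30 (R)-3-(TBS-oxy)-2-methylpropanoic acid
Conditions: LiOH, THF/H2O, 0 °C; then dilute HCl to pH 4
Reagents that add atoms: lithium hydroxide, [Li+].[OH-]
Why: Saponification at low temperature; hydroxide attack at the ester carbonyl is faster than enolisation, so the α-centre should be retained.

Step 22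
Reactants: 30 (R)-3-(TBS-oxy)-2-methylpropanoic acid; 27 8α-hydroxy triene lactone
Product: 32 8α-[(R)-3-(TBS-oxy)-2-methylpropanoyloxy] triene lactone (15-TBDPS ether), via mixed anhydride 31 (not isolated)
Conditions: 2,4,6-Cl3C6H2COCl, Et3N, THF, rt; then 27, DMAP, PhMe, rt
Reagents that add atoms: none
Why: Yamaguchi esterification: the mixed anhydride passes its aliphatic acyl group through the acylpyridinium to the equatorial C8 hydroxyl under mild conditions that should preserve the α-centre of the acid and the lactone.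

Step 23
Reactants: 32 8α-[(R)-3-(TBS-oxy)-2-methylpropanoyloxy] triene lactone (15-TBDPS ether)
Product: 33 (3aR,4S,6R,7R,7aR)-6-ethenyl-7-(3-hydroxyprop-1-en-2-yl)-6-methyl-3-methylidene-2-oxooctahydro-1-benzofuran-4-yl (2R)-3-hydroxy-2-methylpropanoate
Conditions: HF·pyridine, pyridine, THF, 0 °C → rt
Reagents that add atoms: none
Why: Fluoride-mediated cleavage of both primary silyl ethers in a buffered, weakly acidic medium, which should avoid acyl migration, epimerisation and conjugate addition to the lactone.

## Compound list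

1 | (R)-4-benzyl-1,3-oxazolidin-2-one | O=C1N[C@H](Cc2ccccc2)CO1 | starting material
2 | 3-methylbut-2-enoyl chloride | CC(C)=CC(=O)Cl | starting material
3 | (R)-4-benzyl-3-(3-methylbut-2-enoyl)-1,3-oxazolidin-2-one | CC(C)=CC(=O)N1C(=O)OC[C@H]1Cc2ccccc2 | intermediate
4 | 2-[(tert-butyldiphenylsilyl)oxy]acetaldehyde | O=CCO[Si](c1ccccc1)(c2ccccc2)C(C)(C)C | starting material
5 | (R)-4-benzyl-3-[(2R,3R)-4-(TBDPS-oxy)-3-hydroxy-2-(prop-1-en-2-yl)butanoyl]-1,3-oxazolidin-2-one | C=C(C)[C@@H](C(=O)N1C(=O)OC[C@H]1Cc2ccccc2)[C@@H](O)CO[Si](c3ccccc3)(c4ccccc4)C(C)(C)C | intermediate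
6 | (2R,3R)-4-(TBDPS-oxy)-3-hydroxy-N-methoxy-N-methyl-2-(prop-1-en-2-yl)butanamide | C=C(C)[C@@H](C(=O)N(C)OC)[C@@H](O)CO[Si](c1ccccc1)(c2ccccc2)C(C)(C)C | intermediate
7 | (2R,3R)-4-(TBDPS-oxy)-N-methoxy-N-methyl-2-(prop-1-en-2-yl)-3-(TES-oxy)butanamide | C=C(C)[C@@H](C(=O)N(C)OC)[C@@H](O[Si](CC)(CC)CC)CO[Si](c1ccccc1)(c2ccccc2)C(C)(C)C | intermediate
8 | (2R,3R)-4-(TBDPS-oxy)-2-(prop-1-en-2-yl)-3-(TES-oxy)butanal | C=C(C)[C@@H](C=O)[C@@H](O[Si](CC)(CC)CC)CO[Si](c1ccccc1)(c2ccccc2)C(C)(C)C | intermediate
9 | (S)-4-benzyl-1,3-oxazolidin-2-one | O=C1N[C@@H](Cc2ccccc2)CO1 | starting material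
10 | methyl 4-chloro-4-oxobutanoate | COC(=O)CCC(=O)Cl | starting material
11 | methyl 4-[(S)-4-benzyl-2-oxo-1,3-oxazolidin-3-yl]-4-oxobutanoate | COC(=O)CCC(=O)N1C(=O)OC[C@@H]1Cc2ccccc2 | intermediate
12 | methyl (3S,4R,5S,6R)-3-[(S)-4-benzyl-2-oxo-1,3-oxazolidine-3-carbonyl]-7-(TBDPS-oxy)-4-hydroxy-5-(prop-1-en-2-yl)-6-(TES-oxy)heptanoate | C=C(C)[C@H]([C@@H](O[Si](CC)(CC)CC)CO[Si](c1ccccc1)(c2ccccc2)C(C)(C)C)[C@@H](O)[C@H](CC(=O)OC)C(=O)N3C(=O)OC[C@@H]3Cc4ccccc4 | intermediate
13 | (S)-4-benzyl-3-[(2R,3S)-2-{(3S,4R)-5-(TBDPS-oxy)-2-methyl-4-(TES-oxy)pent-1-en-3-yl}-5-oxooxolane-3-carbonyl]-1,3-oxazolidin-2-one | C=C(C)[C@H]([C@@H](O[Si](CC)(CC)CC)CO[Si](c1ccccc1)(c2ccccc2)C(C)(C)C)[C@H]3OC(=O)C[C@@H]3C(=O)N4C(=O)OC[C@@H]4Cc5ccccc5 | intermediate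
14 | S-ethyl (2R,3S)-2-{(3S,4R)-5-(TBDPS-oxy)-2-methyl-4-(TES-oxy)pent-1-en-3-yl}-5-oxooxolane-3-carbothioate | C=C(C)[C@H]([C@@H](O[Si](CC)(CC)CC)CO[Si](c1ccccc1)(c2ccccc2)C(C)(C)C)[C@H]3OC(=O)C[C@@H]3C(=O)SCC | intermediate
15 | (2R,3S)-2-{(3S,4R)-5-(TBDPS-oxy)-2-methyl-4-(TES-oxy)pent-1-en-3-yl}-5-oxooxolane-3-carbaldehyde | C=C(C)[C@H]([C@@H](O[Si](CC)(CC)CC)CO[Si](c1ccccc1)(c2ccccc2)C(C)(C)C)[C@H]3OC(=O)C[C@@H]3C=O | intermediate
16 | (4R,5S)-4-[(1S)-1-hydroxybut-3-en-1-yl]-5-{(3S,4R)-5-(TBDPS-oxy)-2-methyl-4-(TES-oxy)pent-1-en-3-yl}oxolan-2-one | C=C(C)[C@H]([C@@H](O[Si](CC)(CC)CC)CO[Si](c1ccccc1)(c2ccccc2)C(C)(C)C)[C@H]3OC(=O)C[C@@H]3[C@@H](O)CC=C | intermediate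
17 | (4S,5S)-4-[(1S)-1-(TBS-oxy)but-3-en-1-yl]-5-{(3S,4R)-5-(TBDPS-oxy)-2-methyl-4-(TES-oxy)pent-1-en-3-yl}oxolan-2-one | C=C(C)[C@H]([C@@H](O[Si](CC)(CC)CC)CO[Si](c1ccccc1)(c2ccccc2)C(C)(C)C)[C@H]3OC(=O)C[C@@H]3[C@@H](O[Si](C)(C)C(C)(C)C)CC=C | intermediate
18 | cycloheptene lactone: ring C1, C10, C5, C6, C7, C8, C9 with C1=C10 and 10-methyl; 5β-[(1R)-2-(TBDPS-oxy)-1-(TES-oxy)ethyl]; trans-fused γ-lactone O6(α)–C12(=O)–C11H2 on C7(β); 8α-TBS-oxy | C1=C(C)[C@H]([C@@H](O[Si](CC)(CC)CC)CO[Si](c3ccccc3)(c4ccccc4)C(C)(C)C)[C@H]2OC(=O)C[C@@H]2[C@@H](O[Si](C)(C)C(C)(C)C)C1 | intermediate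
19 | cycloheptene lactone as 18 with free (4R)-hydroxyl: 5β-[(1R)-2-(TBDPS-oxy)-1-hydroxyethyl] | C1=C(C)[C@H]([C@@H](O)CO[Si](c3ccccc3)(c4ccccc4)C(C)(C)C)[C@H]2OC(=O)C[C@@H]2[C@@H](O[Si](C)(C)C(C)(C)C)C1 | intermediate
20 | epoxy alcohol as 19 with 1β,10β-epoxide (oxygen on the face of the C5 side chain, anti to O6 and O8) | [C@@H]12O[C@]1(C)[C@H]([C@@H](O)CO[Si](c4ccccc4)(c5ccccc5)C(C)(C)C)[C@H]3OC(=O)C[C@@H]3[C@@H](O[Si](C)(C)C(C)(C)C)C2 | intermediate
21 | epoxy ketone as 20 with C4 carbonyl: 5β-[2-(TBDPS-oxy)acetyl]-1β,10β-epoxy-10-methylcycloheptane 6α,12-lactone, 8α-TBS-oxy | [C@@H]12O[C@]1(C)[C@H](C(=O)CO[Si](c4ccccc4)(c4ccccc4)C(C)(C)C)[C@H]3OC(=O)C[C@@H]3[C@@H](O[Si](C)(C)C(C)(C)C)C2 | intermediate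
22 | cyclohexane keto aldehyde: ring C5–C10; 10β-formyl, 10α-methyl; 5β-[2-(TBDPS-oxy)acetyl]; trans-fused 6α,12-lactone with C11 on 7β; 8α-TBS-oxy | O=C[C@@]1(C)C[C@H](O[Si](C)(C)C(C)(C)C)[C@H]2CC(=O)O[C@@H]2[C@H]1C(=O)CO[Si](c3ccccc3)(c3ccccc3)C(C)(C)C | intermediate
23 | diene lactone as 22 with 10β-vinyl (C1=C2) and 5β-[3-(TBDPS-oxy)prop-1-en-2-yl] (C4=C3) | C=C[C@@]1(C)C[C@H](O[Si](C)(C)C(C)(C)C)[C@H]2CC(=O)O[C@@H]2[C@H]1C(=C)CO[Si](c3ccccc3)(c3ccccc3)C(C)(C)C | intermediate
24 | Mannich base: 23 with C11 carrying CH2NMe2 (either configuration at C11) | C=C[C@@]1(C)C[C@H](O[Si](C)(C)C(C)(C)C)[C@H]2C(CN(C)C)C(=O)O[C@@H]2[C@H]1C(=C)CO[Si](c3ccccc3)(c3ccccc3)C(C)(C)C | intermediate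
25 | trimethylammonium iodide of 24 | C=C[C@@]1(C)C[C@H](O[Si](C)(C)C(C)(C)C)[C@H]2C(C[N+](C)(C)C)C(=O)O[C@@H]2[C@H]1C(=C)CO[Si](c3ccccc3)(c3ccccc3)C(C)(C)C.[I-] | intermediate
26 | triene lactone as 23 with C11=C13 methylidene (8α-TBS-oxy, 15-TBDPS-oxy) | C=C[C@@]1(C)C[C@H](O[Si](C)(C)C(C)(C)C)[C@H]2C(=C)C(=O)O[C@@H]2[C@H]1C(=C)CO[Si](c3ccccc3)(c3ccccc3)C(C)(C)C | intermediate
27 | 8α-hydroxy triene lactone (15-TBDPS ether of the deacylated target) | C=C[C@@]1(C)C[C@H](O)[C@H]2C(=C)C(=O)O[C@@H]2[C@H]1C(=C)CO[Si](c3ccccc3)(c3ccccc3)C(C)(C)C | intermediate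
28 | methyl (R)-3-hydroxy-2-methylpropanoate | COC(=O)[C@H](C)CO | starting material
29 | methyl (R)-3-(TBS-oxy)-2-methylpropanoate | COC(=O)[C@H](C)CO[Si](C)(C)C(C)(C)C | intermediate
30 | (R)-3-(TBS-oxy)-2-methylpropanoic acid | OC(=O)[C@H](C)CO[Si](C)(C)C(C)(C)C | intermediate
31 | (R)-3-(TBS-oxy)-2-methylpropanoic 2,4,6-trichlorobenzoic anhydride | O=C(OC(=O)[C@H](C)CO[Si](C)(C)C(C)(C)C)c1c(Cl)cc(Cl)cc1Cl | intermediate
32 | 8α-[(R)-3-(TBS-oxy)-2-methylpropanoyloxy] triene lactone, 15-TBDPS ether (bis-silyl ether of the target) | C=C[C@@]1(C)C[C@H](OC(=O)[C@H](C)CO[Si](C)(C)C(C)(C)C)[C@H]2C(=C)C(=O)O[C@@H]2[C@H]1C(=C)CO[Si](c3ccccc3)(c3ccccc3)C(C)(C)C | intermediate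
33 | (3aR,4S,6R,7R,7aR)-6-ethenyl-7-(3-hydroxyprop-1-en-2-yl)-6-methyl-3-methylidene-2-oxooctahydro-1-benzofuran-4-yl (2R)-3-hydroxy-2-methylpropanoate | C=C[C@@]1(C)C[C@H](OC(=O)[C@H](C)CO)[C@H]2C(=C)C(=O)O[C@@H]2[C@H]1C(=C)CO | target

## Step count and least certain steps

Total: 23 steps. Longest linear sequence: 20 steps (steps 1–5, 7–19, 22 and 23).

**Step 16 (key step).** The most likely failures are migration of hydride from C1 in place of C9 (the seven-membered ring is then kept as a ketone), loss of the acidified C5 proton from the C10 cation (the epoxide then opens to an allylic alkoxide), or transannular attack of the O8 ether oxygen on C10. Each is possible because the substrate holds a ketone, a lactone and two silyl ethers that compete for the Lewis acid and surround the cation. The fallback sets out from 20 and comes back at 23. It carries C4 through the rearrangement as a silyl ether instead of a ketone, so C5–H is not acidic while the two β-oxygens still disfavour a hydride shift from C5. Compound 20 is silylated (Et3SiOTf, 2,6-lutidine) to the epoxy triethylsilyl ether F1. The same aluminium reagent should give the ring-contracted aldehyde F2. Wittig methylenation (Ph3P=CH2, THF, −78 → 0 °C) of the aldehyde alone gives the vinyl compound F3. Methanolysis (PPTS, MeOH) gives the alcohol F4, Dess–Martin oxidation gives the vinyl ketone F5, and the zinc–titanium methylenation of step 17 gives 23.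

**Step 17.** The hindered, α-oxygenated C4 ketone may react incompletely, or the Lewis-acidic medium may trigger β-elimination of the lactone oxygen across C5–C6. The fallback sets out from 22 and comes back at 23 by a two-stage Peterson olefination. Addition of Me3SiCH2MgCl/CeCl3 (THF, −78 °C) to both carbonyls gives the bis(β-hydroxysilane) F6, and BF3·OEt2 (CH2Cl2, −78 → 0 °C) eliminates both to 23.

**Step 14.** A homoallylic hydroxyl directs less firmly than an allylic one, so oxygen transfer may be slow and undirected attack on the α face may compete. The fallback sets out from 18 and comes back at 20, and it turns an α-face preference to advantage. NBS in wet DME should form the bromonium ion on the α face and admit water at the tertiary C10 from the β face, giving the bromohydrin F7. Removal of the triethylsilyl group (PPTS, MeOH) gives the bromohydrin alcohol F8, and DBU closes the 10β-alkoxide onto C1 with inversion to give 20.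

**Step 12.** Intermolecular metathesis through the unhindered allyl terminus may outrun closure onto the crowded isopropenyl group. The fallback sets out from 17 and comes back at 19 by changing which substrate enters the metathesis. The triethylsilyl group is removed first (PPTS, MeOH) to give the diene alcohol F9, whose smaller C4 substituent should ease closure, and the same ruthenium catalyst then gives 19 directly.

**Step 19.** Discrimination between the secondary TBS ether and the primary allylic TBDPS ether may be incomplete, and the acid may promote migration of the lactone to the freed O8. The fallback sets out from 26 and comes back at 33. Both silyl groups are removed (excess HF·pyridine) to give the diol F10. The primary allylic hydroxyl alone is silylated (t-BuMe2SiCl, imidazole, −20 °C) to give the mono-silyl ether F11. Esterification with 30 as in step 22 gives the bis-TBS ester F12, and HF·pyridine gives 33.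

## Further compounds

F1 | step 16 | 1β,10β-epoxide of 18: epoxy alcohol 20 as its 4-triethylsilyl ether | [C@@H]12O[C@]1(C)[C@H]([C@@H](O[Si](CC)(CC)CC)CO[Si](c4ccccc4)(c5ccccc5)C(C)(C)C)[C@H]3OC(=O)C[C@@H]3[C@@H](O[Si](C)(C)C(C)(C)C)C2
F2 | step 16 | cyclohexane aldehyde: 10β-formyl, 10α-methyl, 5β-[(1R)-2-(TBDPS-oxy)-1-(TES-oxy)ethyl], 6α,12-lactone, 8α-TBS-oxy | O=C[C@@]1(C)C[C@H](O[Si](C)(C)C(C)(C)C)[C@H]2CC(=O)O[C@@H]2[C@H]1[C@@H](O[Si](CC)(CC)CC)CO[Si](c3ccccc3)(c4ccccc4)C(C)(C)C
F3 | step 16 | 10β-vinyl analogue of F2 | C=C[C@@]1(C)C[C@H](O[Si](C)(C)C(C)(C)C)[C@H]2CC(=O)O[C@@H]2[C@H]1[C@@H](O[Si](CC)(CC)CC)CO[Si](c3ccccc3)(c4ccccc4)C(C)(C)C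
F4 | step 16 | F3 with free (4R)-hydroxyl | C=C[C@@]1(C)C[C@H](O[Si](C)(C)C(C)(C)C)[C@H]2CC(=O)O[C@@H]2[C@H]1[C@@H](O)CO[Si](c3ccccc3)(c4ccccc4)C(C)(C)C
F5 | step 16 | 10β-vinyl C4 ketone: 5β-[2-(TBDPS-oxy)acetyl], 6α,12-lactone, 8α-TBS-oxy | C=C[C@@]1(C)C[C@H](O[Si](C)(C)C(C)(C)C)[C@H]2CC(=O)O[C@@H]2[C@H]1C(=O)CO[Si](c3ccccc3)(c4ccccc4)C(C)(C)C
F6 | step 17 | bis(β-hydroxysilane): 22 with Me3SiCH2 added to C1 and to C4 (carbinol configurations unspecified) | C[Si](C)(C)CC(O)[C@@]1(C)C[C@H](O[Si](C)(C)C(C)(C)C)[C@H]2CC(=O)O[C@@H]2[C@H]1C(O)(C[Si](C)(C)C)CO[Si](c3ccccc3)(c4ccccc4)C(C)(C)C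
F7 | step 14 | bromohydrin of 18: 1α-bromo, 10β-hydroxy, 4-TES ether | O[C@]1(C)[C@H]([C@@H](O[Si](CC)(CC)CC)CO[Si](c3ccccc3)(c4ccccc4)C(C)(C)C)[C@H]2OC(=O)C[C@@H]2[C@@H](O[Si](C)(C)C(C)(C)C)C[C@H]1Br
F8 | step 14 | bromohydrin with free (4R)-hydroxyl: 1α-bromo, 10β-hydroxy | O[C@]1(C)[C@H]([C@@H](O)CO[Si](c3ccccc3)(c4ccccc4)C(C)(C)C)[C@H]2OC(=O)C[C@@H]2[C@@H](O[Si](C)(C)C(C)(C)C)C[C@H]1Br
F9 | step 12 | diene alcohol: 17 without the triethylsilyl group | C=C(C)[C@H]([C@@H](O)CO[Si](c1ccccc1)(c2ccccc2)C(C)(C)C)[C@H]3OC(=O)C[C@@H]3[C@@H](O[Si](C)(C)C(C)(C)C)CC=C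
F10 | step 19 | 8α,15-diol of the triene lactone | C=C[C@@]1(C)C[C@H](O)[C@H]2C(=C)C(=O)O[C@@H]2[C@H]1C(=C)CO
F11 | step 19 | 8α-hydroxy triene lactone, 15-TBS ether | C=C[C@@]1(C)C[C@H](O)[C@H]2C(=C)C(=O)O[C@@H]2[C@H]1C(=C)CO[Si](C)(C)C(C)(C)C
F12 | step 19 | bis-TBS ether of the target | C=C[C@@]1(C)C[C@H](OC(=O)[C@H](C)CO[Si](C)(C)C(C)(C)C)[C@H]2C(=C)C(=O)O[C@@H]2[C@H]1C(=C)CO[Si](C)(C)C(C)(C)C
A1 | alternative 1 | (S)-5-(tert-butyldimethylsilyloxy)-3-methylcyclohex-2-en-1-one | CC1=CC(=O)C[C@@H](O[Si](C)(C)C(C)(C)C)C1
A2 | alternative 1 | tert-butyldiphenyl(prop-2-yn-1-yloxy)silane | C#CCO[Si](c1ccccc1)(c1ccccc1)C(C)(C)C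
A3 | alternative 1 | cis-fused 4-(TBS-oxy)-8-[(TBDPS-oxy)methyl]-6-methylbicyclo[4.2.0]oct-7-en-2-one | C1=C(CO[Si](c3ccccc3)(c3ccccc3)C(C)(C)C)[C@@H]2C(=O)C[C@@H](O[Si](C)(C)C(C)(C)C)C[C@]12C
A4 | alternative 2 | trans-2-ethynyl alcohol: cyclohexane with 6α-hydroxyl, 7β-ethynyl, 8α-[(R)-3-(TBDPS-oxy)-2-methylpropanoyloxy], 10β-vinyl, 5β-[3-(TBDPS-oxy)prop-1-en-2-yl] | C=C[C@@]1(C)C[C@H](OC(=O)[C@H](C)CO[Si](c2ccccc2)(c2ccccc2)C(C)(C)C)[C@@H](C#C)[C@H](O)[C@H]1C(=C)CO[Si](c2ccccc2)(c2ccccc2)C(C)(C)C
A5 | alternative 2 | bis(tert-butyldiphenylsilyl) ether of the target | C=C[C@@]1(C)C[C@H](OC(=O)[C@H](C)CO[Si](c3ccccc3)(c3ccccc3)C(C)(C)C)[C@H]2C(=C)C(=O)O[C@@H]2[C@H]1C(=C)CO[Si](c4ccccc4)(c4ccccc4)C(C)(C)C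
A6 | alternative 3 | open-chain aldehyde with (Z)-2-(pinacolborylmethyl)enoate: methyl ester, C6-TBS ether, C15-TBDPS ether, quaternary C10 with methyl and vinyl | C=C[C@@](C)(CC=O)[C@H](C(=C)CO[Si](c1ccccc1)(c1ccccc1)C(C)(C)C)[C@@H](O[Si](C)(C)C(C)(C)C)/C=C(/CB1OC(C)(C)C(C)(C)O1)C(=O)OC
A7 | alternative 3 | cyclohexanol with free 8α-hydroxyl, C7 methyl acrylate, 6α-TBS-oxy, 15-TBDPS-oxy | C=C[C@@]1(C)C[C@H](O)[C@@H](C(=C)C(=O)OC)[C@H](O[Si](C)(C)C(C)(C)C)[C@H]1C(=C)CO[Si](c2ccccc2)(c2ccccc2)C(C)(C)C
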